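The cyclohexene ring C2–C1=C10–C14–C15′–C4′ that welds the two guaianolide halves is a Diels–Alder retron. Its alkene lies between the tertiary carbinol C2 and a CH2–CH2 bridge that ends at the spiro carbon C4′. Both halves derive from one monomer, 7-epi-dehydrozaluzanin C, reached from dehydrocostus lactone by inversion of C7. In the last step the 2-hydroxy derivative of the monomer is oxidised beside an excess of the monomer. The diketone enolises to a diosphenol whose C14=C10–C1=C2(OH) diene adds to the C4′=C15′ enone. One operation forms two C–C bonds, the six-membered ring and the adjacent fully substituted stereocentres C2 and C4′; the enol oxygen becomes the C2 hydroxyl.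

Key step: step 9

Remark on the chemistry (assumption): read literally, the SMILES has H-6 and H-7 cis in both halves (6S,7R, cis-fused lactones), the 7-epimer of the trans-fused natural series, so the commercial lactone (6S,7S, sold as an isolate of costus root oil) needs the C7 inversion of steps 1–4. Guaiane numbering is used, primed atoms belong to the spiro half, and α is the face of H-1 and H-5.

Step 1
Reactants: 1 (−)-dehydrocostus lactone
Product: 2 11β,13-epoxy-11,13-dihydrodehydrocostus lactone
Conditions: t-BuOOH (decane), n-BuLi, THF, −78 to 0 °C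
Reagents that add atoms: tert-butyl hydroperoxide, CC(C)(C)OO
Why: Weitz–Scheffer nucleophilic epoxidation: the peroxide anion adds only to the electron-poor C11=C13 bond of the α-methylene lactone (C4=C15 and C10=C14 are inert to nucleophiles), and the lactone enolate closes onto oxygen from the β face, the face on which enolates of such trans-fused lactones take up electrophiles, so that the new C11–O bond is β, pseudoaxial and antiperiplanar to H-7α.

Step 2
Reactants: 2 11β,13-epoxy-11,13-dihydrodehydrocostus lactone
Product: 3 13-chloro-11β-hydroxy-11,13-dihydrodehydrocostus lactone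
Conditions: LiCl, AcOH, THF, rt
Reagents that add atoms: lithium chloride, [Li+].[Cl-]
Why: Halohydrin formation from an epoxide with LiX/AcOH is an acid-assisted SN2 opening that here can only take place at the primary C13, since C11 is quaternary and α to the carbonyl, so the C11 configuration is kept.

Step 3
Reactants: 3 13-chloro-11β-hydroxy-11,13-dihydrodehydrocostus lactone
Product: 4 13-chloroguaia-4(15),7(11),10(14)-trien-12,6α-olide
Conditions: SOCl2, pyridine, CH2Cl2, −20 to 0 °C
Reagents that add atoms: none
Why: SOCl2/pyridine dehydration of a tertiary α-hydroxy lactone is an anti E2 elimination of the activated hydroxyl, and the fixed antiperiplanar H-7α together with the gain of a conjugated tetrasubstituted butenolide directs it towards C7, which erases the C7 stereocentre and leaves an activated allylic chloride.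

Step 4
Reactants: 4 13-chloroguaia-4(15),7(11),10(14)-trien-12,6α-olide
Product: 6 7-epi-dehydrocostus lactone, via allylzinc chloride 5 (not isolated)
Conditions: Zn dust, sat. aq NH4Cl/THF, 0 °C to rt
Reagents that add atoms: none
Why: Barbier-type zinc insertion gives the 2-carbonylallylzinc 5, a reagent class (from α-halomethyl butenolides) that takes up electrophiles at the γ-carbon in the SE2′ sense, so protonolysis puts hydrogen on C7 and restores C11=C13, and the proton comes to the butenolide face that bears H-6 (anti to the C6–C5 bond), which sets 7βH (7R) and the cis-fused lactone.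

Step 5
Reactants: 6 7-epi-dehydrocostus lactone
Product: 7 3α-hydroxy-7-epi-dehydrocostus lactone
Conditions: SeO2 (cat.), t-BuOOH, CH2Cl2, 0 °C to rt
Reagents that add atoms: tert-butyl hydroperoxide, CC(C)(C)OO (terminal oxidant, its oxygen is passed on through SeO2)
Why: Catalytic SeO2/t-BuOOH allylic hydroxylation (ene reaction, then [2,3]-shift) attacks the 4(15)-ene at its CH2 flank C3, as is usual for 4(15),10(14)-guaiadienolides, from the convex α face; the C3 stereocentre is removed in step 6, so its configuration is of no consequence.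

Step 6
Reactants: 7 3α-hydroxy-7-epi-dehydrocostus lactone
Product: 8 7-epi-dehydrozaluzanin C
Conditions: Dess–Martin periodinane, CH2Cl2, 0 °C to rt
Reagents that add atoms: none
Why: Dess–Martin oxidation of a secondary allylic alcohol is mild enough to leave the sensitive α-methylene ketone, the α-methylene lactone and all stereocentres untouched.

Step 7
Reactants: 8 7-epi-dehydrozaluzanin C
Product: 9 3-triethylsilyloxy dienol ether of 8
Conditions: Et3SiOTf, Et3N, CH2Cl2, −78 °C
Reagents that add atoms: triethylsilyl triflate, CC[Si](CC)(CC)OS(=O)(=O)C(F)(F)F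
Why: Soft enolisation with a silyl triflate and an amine can only remove a C2 hydrogen, because C4 carries none, and it avoids metal enolates that would add to the Michael acceptors; no stereocentre is touched.

Step 8
Reactants: 9 3-triethylsilyloxy dienol ether of 8
Product: 11 2α-hydroxy-7-epi-dehydrozaluzanin C, via silyloxy epoxide 10 (not isolated)
Conditions: DMDO (1.0 equiv), acetone/CH2Cl2, −78 °C; then AcOH/THF/H2O, 0 °C
Reagents that add atoms: dimethyldioxirane, CC1(C)OO1
Why: Rubottom oxidation: the silyl enol ether C2=C3 is by far the most electron-rich alkene and is epoxidised first, from the convex α face, and mild acid opens 10 to the ketol; the C2 stereocentre is removed in step 9.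

Step 9
Reactants: 11 2α-hydroxy-7-epi-dehydrozaluzanin C; 8 7-epi-dehydrozaluzanin C
Product: 14 target dimer CNP0269880.1, via diketone 12 (not isolated), via diosphenol diene 13 (not isolated)
Conditions: Dess–Martin periodinane (1.05 equiv), 8 (3 equiv), CH2Cl2, argon, dark, 0 °C, then 30 °C
Reagents that add atoms: none
Why: The periodinane oxidises the C2 carbinol of 11 to the diketone 12, whose only enolisable hydrogen (H-1) moves to oxygen under catalysis by the liberated AcOH to give the diosphenol 13, in which C14=C10–C1=C2(OH) is a cisoid 1-oxygenated diene held in place by the seven-membered ring. 13 then adds to the C4′=C15′ enone of 8 in an intermolecular normal-demand Diels–Alder reaction, the closest known type being the cycloaddition of 1-oxygenated semicyclic dienes (dienols, photoenols, 3-hydroxy-2-pyrones) to α-methylene ketones, and a stepwise vinylogous Michael/aldol path would end at the same adduct. The six-membered ring C2–C1–C10–C14–C15′–C4′ is closed by a suprafacial [4+2] union that forms C14–C15′ and C2–C4′ and leaves C1=C10. Regiochemistry follows the ortho rule, since the donor oxygen on C2 puts the largest HOMO coefficient on C14, which meets the β-carbon C15′. C4′ is set by attack on the convex α face of 8 (the side of H-1′ and H-5′), and C2 by the endo arrangement that places the small C3′ carbonyl, not C5′ with its seven-membered ring, over the five-membered ring of 13; this pairing brings 8 onto the β face of 13, which carries only H-6 and H-7 because the cis lactone lies on the α face, so the hydroxyl ends up α and the C2–C4′ bond β. The cross reaction must win over self-addition of 13, which the excess of 8 and the slow release of 13 secure, and the strained s-cis enone of 8 outruns both α-methylene lactones as dienophile.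

Compound list
1 | (−)-dehydrocostus lactone, guaia-4(15),10(14),11(13)-trien-12,6α-olide (1αH,5αH,6βH,7αH, trans-fused lactone) | C=C1CC[C@H]2C(=C)CC[C@H]3C(=C)C(=O)O[C@@H]3[C@H]21 | starting material
2 | 11β,13-epoxy-11,13-dihydrodehydrocostus lactone (spiro-oxirane, C11–O β, C13 α) | C=C1CC[C@H]2C(=C)CC[C@H]3[C@]4(CO4)C(=O)O[C@@H]3[C@H]21 | intermediate
3 | 13-chloro-11β-hydroxy-11,13-dihydrodehydrocostus lactone | C=C1CC[C@H]2C(=C)CC[C@H]3[C@](O)(CCl)C(=O)O[C@@H]3[C@H]21 | intermediate
4 | 13-chloroguaia-4(15),7(11),10(14)-trien-12,6α-olide (1αH,5αH,6βH) | C=C1CC[C@H]2C(=C)CCC3=C(CCl)C(=O)O[C@@H]3[C@H]21 | intermediate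
5 | allylzinc chloride from 4 (ClZn on C13) | C=C1CC[C@H]2C(=C)CCC3=C(C[Zn]Cl)C(=O)O[C@@H]3[C@H]21 | intermediate
6 | 7-epi-dehydrocostus lactone (1αH,5αH,6βH,7βH, cis-fused lactone) | C=C1CC[C@H]2C(=C)CC[C@@H]3C(=C)C(=O)O[C@@H]3[C@H]21 | intermediate
7 | 3α-hydroxy-7-epi-dehydrocostus lactone | C=C1[C@H](O)C[C@H]2C(=C)CC[C@@H]3C(=C)C(=O)O[C@@H]3[C@H]21 | intermediate
8 | 7-epi-dehydrozaluzanin C, 3-oxoguaia-4(15),10(14),11(13)-trien-12,6α-olide (1αH,5αH,6βH,7βH) | C=C1C(=O)C[C@H]2C(=C)CC[C@@H]3C(=C)C(=O)O[C@@H]3[C@H]21 | intermediate
9 | 3-triethylsilyloxyguaia-2,4(15),10(14),11(13)-tetraen-12,6α-olide (1αH,5αH,6βH,7βH) | C=C1C(O[Si](CC)(CC)CC)=C[C@H]2C(=C)CC[C@@H]3C(=C)C(=O)O[C@@H]3[C@H]21 | intermediate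
10 | 2α,3α-epoxy-3β-triethylsilyloxy derivative of 9 | C=C1[C@]2(O[Si](CC)(CC)CC)O[C@@H]2[C@H]3C(=C)CC[C@@H]4C(=C)C(=O)O[C@@H]4[C@@H]13 | intermediate
11 | 2α-hydroxy-7-epi-dehydrozaluzanin C | C=C1C(=O)[C@H](O)[C@H]2C(=C)CC[C@@H]3C(=C)C(=O)O[C@@H]3[C@H]21 | intermediate
12 | 2,3-dioxoguaia-4(15),10(14),11(13)-trien-12,6α-olide (1αH,5αH,6βH,7βH) | C=C1C(=O)C(=O)[C@H]2C(=C)CC[C@@H]3C(=C)C(=O)O[C@@H]3[C@H]21 | intermediate
13 | 2-hydroxy-3-oxoguaia-1,4(15),10(14),11(13)-tetraen-12,6α-olide (5αH,6βH,7βH), the diosphenol diene | C=C1C(=O)C(O)=C2C(=C)CC[C@@H]3C(=C)C(=O)O[C@@H]3[C@H]21 | intermediate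
14 | CNP0269880.1 (2α-OH, C2–C4′ β on the diene half; at C4′ C2 is α and C15′ β; both lactones cis-fused) | C=C1C(=O)[C@]2(O)C3=C(CC[C@@H]4C(=C)C(=O)O[C@@H]4[C@@H]13)CC[C@]21C(=O)C[C@H]2C(=C)CC[C@@H]3C(=C)C(=O)O[C@@H]3[C@H]21 | target

Total step count: 9. Longest linear sequence: 9 steps from 1. The route is linear to 8, which enters twice: as the dienophile and, through steps 7 and 8, as the source of the diene.

Steps most likely to fail

Step 9.
- What may go wrong:
  - The Z-configured dienol may re-ketonise by a 1,5-hydrogen shift from oxygen to C14.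
  - The diene may add to its own C4=C15 enone.
  - A hydrogen bond from the enol OH to the C3′ carbonyl may favour the exo arrangement and erode endo and facial selectivity.
- Fallback (sets out from 11, comes back at 14): the dienol is taken out of play as its silyl ether.
  - 11 is oxidised as before but without 8, and the crude diosphenol 13 is capped at −78 °C with Me3SiOTf/2,6-lutidine to the 2-trimethylsilyloxy diene F1. This diene can neither shift hydrogen to C14 nor donate a hydrogen bond.
  - F1 and 8 are united in a separate thermal or high-pressure Diels–Alder reaction to the silyl ether of the adduct F2.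
  - Aqueous citric acid in THF then frees 14.

Step 4.
- What may go wrong:
  - Protonation may take place at the primary terminus C13 instead of C7.
  - Two allyl units may couple in the Wurtz manner.
  - The proton may be delivered with poor facial selectivity at C7.
- Fallback (sets out from 4, comes back at 6): hydrogen is delivered by a sigmatropic process instead of by protonolysis.
  - N-Alkylation of N-isopropylidene-N′-(2-nitrobenzenesulfonyl)hydrazine with 4 (K2CO3, DMF, 0 °C) gives the sulfonyl hydrazone F3.
  - In CF3CH2OH/H2O it loses acetone and the sulfinic acid to give the allylic diazene F4.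
  - F4 expels N2 in a retro-ene reaction that can only place hydrogen on C7 and the double bond at C11=C13, again from the face that bears H-6, and so gives 6.

Step 3.
- What may go wrong:
  - The elimination may take a hydrogen from C13 rather than H-7.
  - If the epoxidation of step 1 takes the α face, no antiperiplanar hydrogen stands at C7.
- Fallback (sets out from 2, comes back at 4): C13 is cut off and put back, so that C7 is planarised by tautomerism and not by elimination.
  - H5IO6 in aqueous THF cleaves the epoxide of 2 to the 13-nor α-keto lactone in its enol form, the 11-hydroxy butenolide F5.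
  - PhNTf2/Et3N gives the enol triflate F6.
  - Stille coupling with Bu3SnCH2OH (Pd(PPh3)4, LiCl, dioxane) gives the 13-hydroxy butenolide F7.
  - An Appel reaction (PPh3, CCl4) gives 4.

Further compounds
F1 | step 9 | 2-trimethylsilyloxy-3-oxoguaia-1,4(15),10(14),11(13)-tetraen-12,6α-olide (5αH,6βH,7βH) | C=C1C(=O)C(O[Si](C)(C)C)=C2C(=C)CC[C@@H]3C(=C)C(=O)O[C@@H]3[C@H]21
F2 | step 9 | 2-O-trimethylsilyl ether of 14 | C=C1C(=O)[C@]2(O[Si](C)(C)C)C3=C(CC[C@@H]4C(=C)C(=O)O[C@@H]4[C@@H]13)CC[C@]21C(=O)C[C@H]2C(=C)CC[C@@H]3C(=C)C(=O)O[C@@H]3[C@H]21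
F3 | step 4 | 13-[N-(2-nitrobenzenesulfonyl)-N′-isopropylidenehydrazino]guaia-4(15),7(11),10(14)-trien-12,6α-olide | C=C1CC[C@H]2C(=C)CCC3=C(CN(N=C(C)C)S(=O)(=O)c4ccccc4[N+](=O)[O-])C(=O)O[C@@H]3[C@H]21
F4 | step 4 | 13-diazenylguaia-4(15),7(11),10(14)-trien-12,6α-olide (allylic diazene) | C=C1CC[C@H]2C(=C)CCC3=C(CN=N)C(=O)O[C@@H]3[C@H]21
F5 | step 3 | 11-hydroxy-13-norguaia-4(15),7(11),10(14)-trien-12,6α-olide | C=C1CC[C@H]2C(=C)CCC3=C(O)C(=O)O[C@@H]3[C@H]21
F6 | step 3 | 11-trifluoromethanesulfonyloxy-13-norguaia-4(15),7(11),10(14)-trien-12,6α-olide | C=C1CC[C@H]2C(=C)CCC3=C(OS(=O)(=O)C(F)(F)F)C(=O)O[C@@H]3[C@H]21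
F7 | step 3 | 13-hydroxyguaia-4(15),7(11),10(14)-trien-12,6α-olide | C=C1CC[C@H]2C(=C)CCC3=C(CO)C(=O)O[C@@H]3[C@H]21
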